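**Retrosynthetic overview**
- Target ⇐ global hydrogenolysis of the tetradeca-O-benzyl ether ⇐ double Steglich galloylation of octa-O-benzyl procyanidin B5 with tri-O-benzylgallic acid.
- The lower pyran ring is built last: C4–C4a by 6-endo epoxide–arene cyclisation, O1–C2 by Mitsunobu etherification (inversion) of a flavanyl-phloroglucinol with an erythro aryl epoxy alcohol.
- Interflavan bond (key step): one-flask DDQ C4–H oxidation of tetra-O-benzylepicatechin and Friedel–Crafts capture by phloroglucinol, whose three-fold symmetry is broken. All three CH of phloroglucinol are equivalent, so no C6/C8 question arises; the 4→6 topology follows from closing the ring through the oxygen para to the new bond.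
- Ring order: upper unit from (−)-epicatechin → lower A ring from phloroglucinol → lower C ring (O1–C2, then C4–C4a). The lower B-ring/C2–C3 piece comes from 3,4-bis(benzyloxy)benzaldehyde by vinyl addition and Sharpless kinetic resolution.

Assumption: 3,4-bis(benzyloxy)benzaldehyde, (−)-epicatechin, phloroglucinol and 3,4,5-tris(benzyloxy)benzoic acid are bought, and a telescoped one-flask operation counts as one step.

**Step 1**
Reactants: 1 3,4-bis(benzyloxy)benzaldehyde
Product: 2 rac-1-[3,4-bis(benzyloxy)phenyl]prop-2-en-1-ol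
Conditions: CH2=CHMgBr (1.2 equiv), THF, −78 → 0 °C; aq. NH4Cl
Reagents that add atoms: vinylmagnesium bromide, C=C[Mg]Br
Why: Grignard 1,2-addition to the aryl aldehyde gives the racemic aryl vinyl carbinol, which the next step resolves.

**Step 2**
Reactants: 2 rac-1-[3,4-bis(benzyloxy)phenyl]prop-2-en-1-ol
Product: 3 (S)-[3,4-bis(benzyloxy)phenyl][(2R)-oxiran-2-yl]methanol (erythro)
Conditions: Ti(OiPr)4 (15 mol %), L-(+)-DIPT (18 mol %), t-BuOOH (0.6 equiv), 4 Å MS, CH2Cl2, −20 °C
Reagents that add atoms: tert-butyl hydroperoxide, CC(C)(C)OO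
Why: Sharpless kinetic resolution (Katsuki–Sharpless epoxidation) with L-(+)-tartrate epoxidises only the fast (R)-carbinol, erythro-selectively, which fixes the carbinol (S) and oxirane (R) centres of 3 (≤50 %, the slow (S)-alcohol stays behind).

**Step 3**
Reactants: 4 (−)-epicatechin, (2R,3R)
Product: 5 5,7,3',4'-tetra-O-benzyl-(−)-epicatechin
Conditions: BnBr (4.4 equiv), K2CO3, DMF, 0 °C → rt, Ar
Reagents that add atoms: benzyl bromide, BrCc1ccccc1
Why: Williamson etherification alkylates the four phenols only, leaving the secondary 3-OH and the C2/C3 centres untouched.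

**Step 4 (key step)**
Reactants: 5 5,7,3',4'-tetra-O-benzyl-(−)-epicatechin; 6 phloroglucinol
Product: 8 5,7,3',4'-tetra-O-benzylepicatechin-(4β→2)-phloroglucinol, (2R,3R,4S), via (2R,3R,4S)-4-(2-ethoxyethoxy)-5,7,3',4'-tetra-O-benzylepicatechin 7 (not isolated)
Conditions: DDQ (1.3 equiv), HOCH2CH2OEt (3 equiv), CH2Cl2, rt, 2 h; then 6 (6 equiv) in THF, Sc(OTf)3 (10 mol %), −20 → 0 °C
Reagents that add atoms: 2-ethoxyethanol, CCOCCO (gives the 4-alkoxy group of 7 only; lost again on the way to 8)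
Why: Proposed new method: DDQ abstracts the pseudo-axial C4 hydride (the A ring is transiently dearomatised to a para-quinone-methide oxocarbenium) and 2-ethoxyethanol traps it as the known 4β-ether 7, whose Sc(OTf)3-catalysed re-ionisation in the same flask lets excess phloroglucinol attack in a Friedel–Crafts alkylation anti to the axial 3-OH (4β, 3,4-trans) at any of its three equivalent CH, so one regioisomer forms and the symmetry of 6 is broken; the closest known reaction types are the two-pot DDQ 4-alkoxylation/Lewis-acid flavanyl coupling and DDQ cross-dehydrogenative couplings.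

**Step 5**
Reactants: 8 5,7,3',4'-tetra-O-benzylepicatechin-(4β→2)-phloroglucinol; 3 (S)-[3,4-bis(benzyloxy)phenyl][(2R)-oxiran-2-yl]methanol
Product: 9 4-O-{(R)-[3,4-bis(benzyloxy)phenyl][(2R)-oxiran-2-yl]methyl} ether of 8 (ether on the phloroglucinol OH para to the flavanyl group)
Conditions: 3 (1.2 equiv), PPh3, DIAD, THF–toluene, 0 °C → rt
Reagents that add atoms: none
Why: Mitsunobu etherification: the only phenol without a bulky ortho neighbour displaces the oxyphosphonium of 3 by SN2 with inversion (S → R at the future C2, the adjacent epoxide disfavouring SN1), while the hindered axial 3-OH of the upper unit should not be activated.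

**Step 6**
Reactants: 9 the aryl epoxybenzyl ether
Product: 10 5,7,3',4'-tetra-O-benzylepicatechin-(4β→6)-3',4'-di-O-benzylepicatechin (lower unit 2R,3R; free 5-OH, 7-OH and both 3-OH)
Conditions: BF3·OEt2 (0.3 equiv), CH2Cl2, −78 → −40 °C
Reagents that add atoms: none
Why: Friedel–Crafts epoxide–arene cyclisation: either of the two equivalent CH ortho to the ether oxygen attacks the terminal epoxide carbon (6-endo), forming C4–C4a without touching a stereocentre (2,3-cis 3-ol), and because the ring oxygen lies para to the interflavan bond only the 4→6 topology can result.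

**Step 7**
Reactants: 10 the hexa-O-benzyl dimer with two free phenols
Product: 11 5,7,3',4'-tetra-O-benzylepicatechin-(4β→6)-5,7,3',4'-tetra-O-benzylepicatechin (octa-O-benzyl procyanidin B5)
Conditions: BnBr (2.4 equiv), K2CO3, DMF, rt
Reagents that add atoms: benzyl bromide, BrCc1ccccc1
Why: Williamson O-benzylation masks the two remaining phenols before acylation, K2CO3 deprotonating phenols but not the two secondary alcohols.

**Step 8**
Reactants: 11 octa-O-benzyl procyanidin B5; 12 3,4,5-tris(benzyloxy)benzoic acid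
Product: 13 3,3'-bis-O-[3,4,5-tris(benzyloxy)benzoyl] derivative of 11 (tetradeca-O-benzyl procyanidin B5 3,3'-di-O-gallate)
Conditions: 12 (3 equiv), DCC (3.3 equiv), DMAP (1 equiv), CH2Cl2, rt → 40 °C
Reagents that add atoms: none
Why: Steglich esterification acylates both secondary 3-hydroxyls with retention of configuration, no other free OH being left.

**Step 9**
Reactants: 13 tetradeca-O-benzyl procyanidin B5 3,3'-di-O-gallate
Product: 14 procyanidin B-5 3,3'-di-O-gallate
Conditions: H2 (1 atm), 20 % Pd(OH)2/C, THF–MeOH–H2O (20:20:1), rt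
Reagents that add atoms: none
Why: Pd-catalysed hydrogenolysis removes all fourteen benzyl ethers under neutral conditions without touching the gallate esters, the stereocentres or the interflavan bond.

**Compound list**
1 | 3,4-bis(benzyloxy)benzaldehyde | O=Cc1ccc(OCc2ccccc2)c(OCc2ccccc2)c1 | starting material
2 | rac-1-[3,4-bis(benzyloxy)phenyl]prop-2-en-1-ol | C=CC(O)c1ccc(OCc2ccccc2)c(OCc2ccccc2)c1 | intermediate
3 | (S)-[3,4-bis(benzyloxy)phenyl][(2R)-oxiran-2-yl]methanol | O[C@@H](c1ccc(OCc2ccccc2)c(OCc2ccccc2)c1)[C@H]1CO1 | intermediate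
4 | (−)-epicatechin | O[C@@H]1Cc2c(O)cc(O)cc2O[C@@H]1c1ccc(O)c(O)c1 | starting material
5 | 5,7,3',4'-tetra-O-benzyl-(−)-epicatechin | O[C@@H]1Cc2c(OCc3ccccc3)cc(OCc3ccccc3)cc2O[C@@H]1c1ccc(OCc2ccccc2)c(OCc2ccccc2)c1 | intermediate
6 | phloroglucinol | Oc1cc(O)cc(O)c1 | starting material
7 | (2R,3R,4S)-4-(2-ethoxyethoxy)-5,7,3',4'-tetra-O-benzylepicatechin | O[C@@H]1[C@@H](OCCOCC)c2c(OCc3ccccc3)cc(OCc3ccccc3)cc2O[C@@H]1c1ccc(OCc2ccccc2)c(OCc2ccccc2)c1 | intermediate (not isolated)
8 | 5,7,3',4'-tetra-O-benzylepicatechin-(4β→2)-phloroglucinol | O[C@@H]1[C@@H](c2c(O)cc(O)cc2O)c2c(OCc3ccccc3)cc(OCc3ccccc3)cc2O[C@@H]1c1ccc(OCc2ccccc2)c(OCc2ccccc2)c1 | intermediate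
9 | 4-O-{(R)-[3,4-bis(benzyloxy)phenyl][(2R)-oxiran-2-yl]methyl} ether of 8 | O[C@@H]1[C@@H](c2c(O)cc(O[C@H](c3ccc(OCc4ccccc4)c(OCc4ccccc4)c3)[C@H]3CO3)cc2O)c2c(OCc3ccccc3)cc(OCc3ccccc3)cc2O[C@@H]1c1ccc(OCc2ccccc2)c(OCc2ccccc2)c1 | intermediate
10 | 5,7,3',4'-tetra-O-benzylepicatechin-(4β→6)-3',4'-di-O-benzylepicatechin | O[C@@H]1[C@@H](c2c(O)cc3c(c2O)C[C@@H](O)[C@@H](c2ccc(OCc4ccccc4)c(OCc4ccccc4)c2)O3)c2c(OCc3ccccc3)cc(OCc3ccccc3)cc2O[C@@H]1c1ccc(OCc2ccccc2)c(OCc2ccccc2)c1 | intermediate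
11 | octa-O-benzyl procyanidin B5 | O[C@@H]1[C@@H](c2c(OCc4ccccc4)cc3c(c2OCc4ccccc4)C[C@@H](O)[C@@H](c2ccc(OCc4ccccc4)c(OCc4ccccc4)c2)O3)c2c(OCc3ccccc3)cc(OCc3ccccc3)cc2O[C@@H]1c1ccc(OCc2ccccc2)c(OCc2ccccc2)c1 | intermediate
12 | 3,4,5-tris(benzyloxy)benzoic acid | OC(=O)c1cc(OCc2ccccc2)c(OCc2ccccc2)c(OCc2ccccc2)c1 | starting material
13 | tetradeca-O-benzyl procyanidin B5 3,3'-di-O-gallate | O=C(O[C@@H]1[C@@H](c2c(OCc4ccccc4)cc3c(c2OCc4ccccc4)C[C@@H](OC(=O)c2cc(OCc4ccccc4)c(OCc4ccccc4)c(OCc4ccccc4)c2)[C@@H](c2ccc(OCc4ccccc4)c(OCc4ccccc4)c2)O3)c2c(OCc3ccccc3)cc(OCc3ccccc3)cc2O[C@@H]1c1ccc(OCc2ccccc2)c(OCc2ccccc2)c1)c1cc(OCc2ccccc2)c(OCc2ccccc2)c(OCc2ccccc2)c1 | intermediate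
14 | procyanidin B-5 3,3'-di-O-gallate | O=C(O[C@@H]1[C@@H](c2c(O)cc3c(c2O)C[C@@H](OC(=O)c2cc(O)c(O)c(O)c2)[C@@H](c2ccc(O)c(O)c2)O3)c2c(O)cc(O)cc2O[C@@H]1c1ccc(O)c(O)c1)c1cc(O)c(O)c(O)c1 | target

**Step count**
Total: 9 steps. Longest linear sequence: 7 steps (4 → 14, steps 3–9); the two-step branch 1 → 3 joins at step 5.

**Steps most likely to fail, with fallbacks**

Step 4 (one-flask oxidation/Friedel–Crafts; residual DDQ or the free phenols may interfere). The fallback sets out from 5 and comes back at 8. The DDQ/2-ethoxyethanol oxidation is run alone and 7 is isolated. Its ether is exchanged with benzyl mercaptan under catalytic Lewis acid for the thioether 4β-benzylthio-5,7,3',4'-tetra-O-benzylepicatechin F1. F1 is then activated thiophilically with AgBF4 in THF at 0 °C in the presence of excess 6, an oxidant-free and nearly neutral C–S activation in place of acid ionisation of an ether, to give 8.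

Step 5 (site selectivity of the Mitsunobu reaction among three phenols rests on sterics alone). The fallback sets out from 8 and comes back at 11. The unhindered phenol is first capped with TIPSCl/imidazole to give the 4-O-triisopropylsilyl ether of 8 F2. The two hindered phenols are benzylated (BnBr, K2CO3) to the 2,6-di-O-benzyl-4-O-triisopropylsilyl derivative F3, and TBAF releases the 2,6-di-O-benzyl mono-phenol F4, which has a single free phenolic OH. Mitsunobu reaction of F4 with 3 gives the 2,6-di-O-benzyl epoxybenzyl ether F5, and BF3·OEt2 cyclisation of F5 gives 11 directly, so steps 6 and 7 fall away.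

Step 6 (acid may ionise the electron-rich benzylic C2–O bond or give 5-exo opening). The fallback sets out from 9 and comes back at 11, replacing the cationic ring closure by an anionic one. The free-phenol ring of 9, the only ring activated enough, is mono-iodinated (NIS or I2/morpholine, 1 equiv) at one of the two equivalent CH to give the iodo derivative of 9 F6. Benzylation of its two phenols gives the di-O-benzyl aryl iodide F7. After deprotonation of the 3-OH, iodine–lithium exchange (n-BuLi, THF, −78 °C) gives an aryllithium that opens the epoxide at its terminal carbon (anionic pyran cyclisation) to give 11.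

**Further compounds**
F1 | step 4 | 4β-benzylthio-5,7,3',4'-tetra-O-benzylepicatechin | O[C@@H]1[C@@H](SCc2ccccc2)c2c(OCc3ccccc3)cc(OCc3ccccc3)cc2O[C@@H]1c1ccc(OCc2ccccc2)c(OCc2ccccc2)c1
F2 | step 5 | 4-O-triisopropylsilyl ether of 8 | O[C@@H]1[C@@H](c2c(O)cc(O[Si](C(C)C)(C(C)C)C(C)C)cc2O)c2c(OCc3ccccc3)cc(OCc3ccccc3)cc2O[C@@H]1c1ccc(OCc2ccccc2)c(OCc2ccccc2)c1
F3 | step 5 | 2,6-di-O-benzyl-4-O-triisopropylsilyl derivative of 8 | O[C@@H]1[C@@H](c2c(OCc4ccccc4)cc(O[Si](C(C)C)(C(C)C)C(C)C)cc2OCc4ccccc4)c2c(OCc3ccccc3)cc(OCc3ccccc3)cc2O[C@@H]1c1ccc(OCc2ccccc2)c(OCc2ccccc2)c1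
F4 | step 5 | 2,6-di-O-benzyl derivative of 8 (free 4-OH) | O[C@@H]1[C@@H](c2c(OCc4ccccc4)cc(O)cc2OCc4ccccc4)c2c(OCc3ccccc3)cc(OCc3ccccc3)cc2O[C@@H]1c1ccc(OCc2ccccc2)c(OCc2ccccc2)c1
F5 | step 5 | 2,6-di-O-benzyl derivative of 9 | O[C@@H]1[C@@H](c2c(OCc4ccccc4)cc(O[C@H](c3ccc(OCc4ccccc4)c(OCc4ccccc4)c3)[C@H]3CO3)cc2OCc4ccccc4)c2c(OCc3ccccc3)cc(OCc3ccccc3)cc2O[C@@H]1c1ccc(OCc2ccccc2)c(OCc2ccccc2)c1
F6 | step 6 | 3-iodo derivative of 9 (iodine ortho to the ether oxygen) | O[C@@H]1[C@@H](c2c(O)c(I)c(O[C@H](c3ccc(OCc4ccccc4)c(OCc4ccccc4)c3)[C@H]3CO3)cc2O)c2c(OCc3ccccc3)cc(OCc3ccccc3)cc2O[C@@H]1c1ccc(OCc2ccccc2)c(OCc2ccccc2)c1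
F7 | step 6 | 2,6-di-O-benzyl-3-iodo derivative of 9 | O[C@@H]1[C@@H](c2c(OCc4ccccc4)c(I)c(O[C@H](c3ccc(OCc4ccccc4)c(OCc4ccccc4)c3)[C@H]3CO3)cc2OCc4ccccc4)c2c(OCc3ccccc3)cc(OCc3ccccc3)cc2O[C@@H]1c1ccc(OCc2ccccc2)c(OCc2ccccc2)c1
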